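## Retrosynthetic overview

- Target 12 is traced back through silyl ether 11, aldehyde 10 and diol 9 to diester 8. The C8' ester of 8 becomes C9'H2OH and the arene ester becomes the propenal chain (reduction, benzylic oxidation, Wittig C2 extension, desilylation).
- Structural feature on which the route rests: the dioxane unit O5–C7'(guaiacyl)–C8'–O4 is the five-membered acetal ring O5–C7'–O4 of a 2-aryl-1,3-benzodioxole with one extra carbon, C8', sitting in the C7'–O4 bond. O4 is the ring oxygen ortho to OMe and para to the side-chain carbon.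
- Key disconnection: 8 comes from racemic benzodioxole 5 and ethyl diazoacetate 6, which supplies C8' and its ester and forms C7'–C8' and C8'–O4 in one operation.
- 5 comes from transacetalisation of the vanillin-derived dimethyl acetal 3 with catechol ester 4.
- Ring order: both arenes are bought; the benzodioxole ring is made first (step 3) and then expanded to the 1,4-benzodioxane (step 4).

Key step: step 4

Remark: primed locants and O4/O5 follow neolignan numbering. In ester 8 the C8' descriptor is R for the same spatial arrangement that is 8'S in 9–12, because CO2Et outranks C7'. The ligand antipode that delivers the 7'S series in step 4 has to be fixed by a first screen.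

## Route

Step 1
Reactants: 1 vanillin
Product: 2 3-methoxy-4-(triisopropylsilyloxy)benzaldehyde
Conditions: TIPSCl, imidazole, DMF, rt
Reagents that add atoms: triisopropylsilyl chloride, CC(C)[Si](Cl)(C(C)C)C(C)C
Why: Standard silylation of a phenol; the bulky aryl TIPS ether should survive the later acid, Lewis acid, hydride and ylide steps.

Step 2
Reactants: 2 3-methoxy-4-(triisopropylsilyloxy)benzaldehyde
Product: 3 [4-(dimethoxymethyl)-2-methoxyphenoxy]tri(propan-2-yl)silane
Conditions: HC(OMe)3, cat. p-TsOH, MeOH, rt; Et3N quench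
Reagents that add atoms: trimethyl orthoformate, COC(OC)OC; methanol, CO
Why: Acid-catalysed acetalisation driven by the orthoformate as water scavenger, under conditions an aryl TIPS ether tolerates.

Step 3
Reactants: 3 [4-(dimethoxymethyl)-2-methoxyphenoxy]tri(propan-2-yl)silane; 4 methyl 3,4-dihydroxy-5-methoxybenzoate
Product: 5 methyl 7-methoxy-2-[3-methoxy-4-(triisopropylsilyloxy)phenyl]-1,3-benzodioxole-5-carboxylate (racemic at the acetal carbon)
Conditions: cat. PPTS, toluene, 110 °C, MeOH removed through 4 Å MS; Et3N-deactivated silica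
Reagents that add atoms: none
Why: Transacetalisation of a benzaldehyde dimethyl acetal with a catechol, driven by removal of methanol; the acetal stereocentre forms racemic, which is harmless because it is planarised in step 4.

Step 4
Reactants: 5 methyl 7-methoxy-2-[3-methoxy-4-(triisopropylsilyloxy)phenyl]-1,3-benzodioxole-5-carboxylate; 6 ethyl diazoacetate
Product: 8 2-ethyl 6-methyl (2R,3S)-8-methoxy-3-[3-methoxy-4-(triisopropylsilyloxy)phenyl]-2,3-dihydro-1,4-benzodioxine-2,6-dicarboxylate (trans; C2 = C8'; C3 = C7'), via diazonium phenoxide 7 (not isolated)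
Conditions: Sc(OTf)3 (10 mol %), chiral N,N'-dioxide ligand (pipecolic acid-derived bis(2,6-diisopropylanilide), 11 mol %, antipode selected for 7'S), 6 (1.5 equiv, slow addition), 4 Å MS, CH2Cl2, −20 → 0 °C
Reagents that add atoms: none
Why: Proposed new method: Sc(III), held in a five-membered chelate by O4 and the neighbouring OMe oxygen, should ionise the C7'–O4 bond of 5 to an O5-aryl oxocarbenium ion carrying the Sc-bound O4 phenoxide on the same arene; the nucleophilic carbon of 6 adds to C7' (C7'–C8' bond) to give 7, and O4 then displaces N2 at C8' with inversion (C8'–O4 bond), a formal [1,2]-shift of C7' from O4 to the diazo carbon. The closest known reactions are the Lewis-acid-promoted insertion of diazoacetates into a C–O bond of acyclic acetals and orthoformates, the carbenoid ring expansion of 1,3-dioxolanes to 1,4-dioxanes, and Sc(III)/N,N'-dioxide-catalysed enantioselective additions of α-diazo esters to carbonyl groups. The dioxane ring closes by a 6-exo-tet SN2 displacement. C7' is set by enantiofacial attack of 6 on the planar oxocarbenium ion inside the chiral pocket of the ligand on the adjacent Sc–O4 centre, so both enantiomers of 5 converge; C8' follows from the diastereomer of 7 that closes fastest through a half-chair transition state with aryl and CO2Et pseudo-equatorial (addition of 6 to the strongly stabilised cation is expected to be reversible), the inversion itself being stereospecific. The step needs ionisation at O4 and not O5, which the substrate secures by the O4/OMe chelate, by the para CO2Me group that makes O4 the better nucleofuge, and by O5 (only meta to the ester) being the better donor to the cation, while the TIPS group keeps Sc off the guaiacyl oxygens. It also needs ring closure to outrun 1,2-aryl and 1,2-hydride shifts in 7, for which the phenoxide held next to C8' is the provision, and the C7'–O5 bond of 8, flanked by the ester-bearing carbon, should not ionise under these conditions.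

Step 5
Reactants: 8 trans-(2R,3S) diester
Product: 9 {(2S,3S)-8-methoxy-3-[3-methoxy-4-(triisopropylsilyloxy)phenyl]-2,3-dihydro-1,4-benzodioxine-2,6-diyl}dimethanol
Conditions: DIBAL-H (6 equiv), CH2Cl2, −78 → 0 °C; Rochelle salt
Reagents that add atoms: none
Why: DIBAL-H reduction of both esters to primary alcohols creates C9'H2OH and the benzylic alcohol, leaves the aryl silyl ether intact, and passes through no enolisable intermediate that persists at low temperature, so C8' keeps its configuration.

Step 6
Reactants: 9 (7'S,8'S) diol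
Product: 10 (2S,3S)-2-(hydroxymethyl)-8-methoxy-3-[3-methoxy-4-(triisopropylsilyloxy)phenyl]-2,3-dihydro-1,4-benzodioxine-6-carbaldehyde
Conditions: activated MnO2 (15 equiv), CH2Cl2, rt
Reagents that add atoms: none
Why: MnO2 oxidises benzylic but not saturated primary alcohols, so only the arene CH2OH should become the aldehyde.

Step 7
Reactants: 10 (7'S,8'S) aryl aldehyde
Product: 11 (E)-3-{(2S,3S)-2-(hydroxymethyl)-8-methoxy-3-[3-methoxy-4-(triisopropylsilyloxy)phenyl]-2,3-dihydro-1,4-benzodioxin-6-yl}prop-2-enal
Conditions: Ph3P=CHCHO (1.3 equiv), toluene, 80 °C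
Reagents that add atoms: (triphenylphosphoranylidene)acetaldehyde, O=CC=P(c1ccccc1)(c1ccccc1)c1ccccc1
Why: Wittig reaction with the stabilised formylmethylene ylide should give the (E)-enal, and the neutral ylide tolerates the free C9' hydroxyl.

Step 8
Reactants: 11 TIPS-protected enal
Product: 12 (7'S,8'S)-nocomtal, (E)-3-[(2S,3S)-3-(4-hydroxy-3-methoxyphenyl)-2-(hydroxymethyl)-8-methoxy-2,3-dihydro-1,4-benzodioxin-6-yl]prop-2-enal
Conditions: TBAF (1.1 equiv), AcOH (1.1 equiv), THF, 0 °C
Reagents that add atoms: none
Why: Fluoride cleavage of the aryl silyl ether; the acetic acid buffer keeps the liberated phenol protonated, so neither quinone-methide opening at C7' nor base chemistry of the enal should intervene.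

## Compound list

1 | vanillin | COc1cc(C=O)ccc1O | starting material
2 | 3-methoxy-4-(triisopropylsilyloxy)benzaldehyde | COc1cc(C=O)ccc1O[Si](C(C)C)(C(C)C)C(C)C | intermediate
3 | [4-(dimethoxymethyl)-2-methoxyphenoxy]tri(propan-2-yl)silane | COc1cc(C(OC)OC)ccc1O[Si](C(C)C)(C(C)C)C(C)C | intermediate
4 | methyl 3,4-dihydroxy-5-methoxybenzoate (methyl 3-O-methylgallate) | COC(=O)c1cc(O)c(O)c(OC)c1 | starting material
5 | methyl 7-methoxy-2-[3-methoxy-4-(triisopropylsilyloxy)phenyl]-1,3-benzodioxole-5-carboxylate (racemic) | COC(=O)c1cc(OC)c2OC(c3ccc(O[Si](C(C)C)(C(C)C)C(C)C)c(OC)c3)Oc2c1 | intermediate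
6 | ethyl diazoacetate | CCOC(=O)C=[N+]=[N-] | starting material
7 | ethyl (2S,3S)-2-diazonio-3-[3-methoxy-5-(methoxycarbonyl)-2-oxidophenoxy]-3-[3-methoxy-4-(triisopropylsilyloxy)phenyl]propanoate (zwitterion, Sc-bound at the phenoxide) | COc1cc([C@H](Oc2cc(C(=O)OC)cc(OC)c2[O-])[C@H]([N+]#N)C(=O)OCC)ccc1O[Si](C(C)C)(C(C)C)C(C)C | intermediate
8 | 2-ethyl 6-methyl (2R,3S)-8-methoxy-3-[3-methoxy-4-(triisopropylsilyloxy)phenyl]-2,3-dihydro-1,4-benzodioxine-2,6-dicarboxylate (trans) | COc1cc([C@@H]2Oc3cc(C(=O)OC)cc(OC)c3O[C@H]2C(=O)OCC)ccc1O[Si](C(C)C)(C(C)C)C(C)C | intermediate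
9 | {(2S,3S)-8-methoxy-3-[3-methoxy-4-(triisopropylsilyloxy)phenyl]-2,3-dihydro-1,4-benzodioxine-2,6-diyl}dimethanol | COc1cc([C@@H]2Oc3cc(CO)cc(OC)c3O[C@H]2CO)ccc1O[Si](C(C)C)(C(C)C)C(C)C | intermediate
10 | (2S,3S)-2-(hydroxymethyl)-8-methoxy-3-[3-methoxy-4-(triisopropylsilyloxy)phenyl]-2,3-dihydro-1,4-benzodioxine-6-carbaldehyde | COc1cc([C@@H]2Oc3cc(C=O)cc(OC)c3O[C@H]2CO)ccc1O[Si](C(C)C)(C(C)C)C(C)C | intermediate
11 | (E)-3-{(2S,3S)-2-(hydroxymethyl)-8-methoxy-3-[3-methoxy-4-(triisopropylsilyloxy)phenyl]-2,3-dihydro-1,4-benzodioxin-6-yl}prop-2-enal | COc1cc([C@@H]2Oc3cc(/C=C/C=O)cc(OC)c3O[C@H]2CO)ccc1O[Si](C(C)C)(C(C)C)C(C)C | intermediate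
12 | (7'S,8'S)-nocomtal | COc1cc([C@@H]2Oc3cc(/C=C/C=O)cc(OC)c3O[C@H]2CO)ccc1O | target

## Step count and risks

Total step count: 8. Longest linear sequence: 8 steps (1 → 12); 4 and 6 enter at steps 3 and 4.

Steps most likely to fail:

1. Step 4 (proposed new method). Possible failure processes:
   - ionisation of the C7'–O5 bond in place of C7'–O4, giving the regioisomeric ring;
   - 1,2-aryl or 1,2-hydride migration in 7 outrunning ring closure;
   - weak face discrimination at C7';
   - closure to the cis ring. A cis fraction could in principle be equilibrated at C8' with an amidine base, but reversible β-elimination of the O5 phenoxide would endanger C7', so this is not relied on.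

   Fallback by known chemistry, setting out from aldehyde 2 and catechol 4 and returning at 8: Roskamp homologation of 2 with 6 (cat. NbCl5 or SnCl2, CH2Cl2) should give ethyl 3-[3-methoxy-4-(triisopropylsilyloxy)phenyl]-3-oxopropanoate F1. NBS bromination gives the α-bromo-β-keto ester F2. O-Alkylation of 4 at its more acidic 4-OH, para to the ester (K2CO3, acetone), gives the α-aryloxy-β-keto ester F3. Ru–TsDPEN asymmetric transfer hydrogenation with dynamic kinetic resolution of this configurationally labile keto ester (HCO2H/Et3N, catalyst antipode chosen for the 2R ester) gives the α-aryloxy-β-hydroxy ester F4, whose carbinol configuration is immaterial. BF3·OEt2 in CH2Cl2 at 0 °C then ionises the p-silyloxybenzylic alcohol, and the free 3-OH (O5) closes the ring under thermodynamic control to trans-8 with C8' untouched.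

2. Step 7. Possible failure processes: sluggish olefination of the electron-rich aldehyde and over-homologation of the product enal to a dienal. Fallback from 10, returning at 11: Wittig reaction with Ph3P=CHCO2Et gives the (E)-cinnamate, ethyl (E)-3-{(2S,3S)-2-(hydroxymethyl)-8-methoxy-3-[3-methoxy-4-(triisopropylsilyloxy)phenyl]-2,3-dihydro-1,4-benzodioxin-6-yl}prop-2-enoate F5. DIBAL-H at −78 °C gives the cinnamyl alcohol F6, and MnO2 oxidises the allylic but not the saturated primary alcohol to give 11.

3. Step 3. Possible failure processes: incomplete transacetalisation with the electron-poor catechol, slow five-membered closure through the oxocarbenium ion, hydrolysis of the acetal on work-up, and partial silyl loss on prolonged heating with acid. Fallback from 2 and 4, returning at 5, reaches the acetal oxidation level by oxidation instead of condensation: NaBH4 reduction of 2 gives [3-methoxy-4-(triisopropylsilyloxy)phenyl]methanol F7. Mitsunobu mono-etherification of 4 (PPh3, DIAD) gives methyl 3-hydroxy-5-methoxy-4-{[3-methoxy-4-(triisopropylsilyloxy)phenyl]methoxy}benzoate F8; the regioisomeric mono-ether would converge on the same product. Anhydrous DDQ with 4 Å MS in CH2Cl2 then removes hydride from the electron-rich benzylic position, and the neighbouring phenol traps the cation to give 5.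

Further compounds
F1 | step 4 | ethyl 3-[3-methoxy-4-(triisopropylsilyloxy)phenyl]-3-oxopropanoate | CCOC(=O)CC(=O)c1ccc(O[Si](C(C)C)(C(C)C)C(C)C)c(OC)c1
F2 | step 4 | ethyl 2-bromo-3-[3-methoxy-4-(triisopropylsilyloxy)phenyl]-3-oxopropanoate (racemic) | CCOC(=O)C(Br)C(=O)c1ccc(O[Si](C(C)C)(C(C)C)C(C)C)c(OC)c1
F3 | step 4 | methyl 4-({1-ethoxy-3-[3-methoxy-4-(triisopropylsilyloxy)phenyl]-1,3-dioxopropan-2-yl}oxy)-3-hydroxy-5-methoxybenzoate (racemic, labile) | CCOC(=O)C(Oc1c(O)cc(C(=O)OC)cc1OC)C(=O)c1ccc(O[Si](C(C)C)(C(C)C)C(C)C)c(OC)c1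
F4 | step 4 | methyl 4-({(2R)-1-ethoxy-3-hydroxy-3-[3-methoxy-4-(triisopropylsilyloxy)phenyl]-1-oxopropan-2-yl}oxy)-3-hydroxy-5-methoxybenzoate (carbinol centre unspecified) | CCOC(=O)[C@H](Oc1c(O)cc(C(=O)OC)cc1OC)C(O)c1ccc(O[Si](C(C)C)(C(C)C)C(C)C)c(OC)c1
F5 | step 7 | ethyl (E)-3-{(2S,3S)-2-(hydroxymethyl)-8-methoxy-3-[3-methoxy-4-(triisopropylsilyloxy)phenyl]-2,3-dihydro-1,4-benzodioxin-6-yl}prop-2-enoate | COc1cc([C@@H]2Oc3cc(/C=C/C(=O)OCC)cc(OC)c3O[C@H]2CO)ccc1O[Si](C(C)C)(C(C)C)C(C)C
F6 | step 7 | (E)-3-{(2S,3S)-2-(hydroxymethyl)-8-methoxy-3-[3-methoxy-4-(triisopropylsilyloxy)phenyl]-2,3-dihydro-1,4-benzodioxin-6-yl}prop-2-en-1-ol | COc1cc([C@@H]2Oc3cc(/C=C/CO)cc(OC)c3O[C@H]2CO)ccc1O[Si](C(C)C)(C(C)C)C(C)C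
F7 | step 3 | [3-methoxy-4-(triisopropylsilyloxy)phenyl]methanol | COc1cc(CO)ccc1O[Si](C(C)C)(C(C)C)C(C)C
F8 | step 3 | methyl 3-hydroxy-5-methoxy-4-{[3-methoxy-4-(triisopropylsilyloxy)phenyl]methoxy}benzoate | COC(=O)c1cc(O)c(OCc2ccc(O[Si](C(C)C)(C(C)C)C(C)C)c(OC)c2)c(OC)c1
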